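The route rests on cutting the trisubstituted C(CH3)=CH double bond of the cyclohexene ring. In one flask an open-chain aldehyde is methylenated under neutral conditions. The resulting 1,7-diene is then closed by ring-closing metathesis, so the aldehyde carbon becomes the ring =CH and the isopropenyl carbon becomes the ring C(CH3)=. The step exploits the position of this alkene between the doubly allylic CH bearing one coumarin and the CH2CH2 arm of the quaternary carbon. That carbon's own vinyl group is neopentylic and stays untouched for a later Heck coupling with the second coumarin. The precursor, a (2R,3R)-aldehyde, gets both stereocentres from an enantioselective boron-enolate Ireland–Claisen rearrangement.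

Key step: step 8

Assumption: the (S,S)-configured boron controller of step 6 is taken to deliver the (2R,3R)-acid; if the sense of induction is the opposite, its equally available mirror image is used.
Assumption: compounds 2 and 18 are taken as catalogue items.

Step 1
Reactants: 1 2-methoxybenzene-1,3-diol; 2 diethyl 2-formylbutanedioate
Product: 3 ethyl 2-(7-hydroxy-8-methoxy-2-oxo-2H-chromen-3-yl)acetate
Conditions: MeSO3H (neat), 0 °C to rt
Reagents that add atoms: none
Why: von Pechmann condensation, in which the protonated formyl group attacks the position para to one hydroxyl of the symmetrical phenol and the neighbouring hydroxyl lactonises with the geminal ester, so only the 7-hydroxy-8-methoxy pattern with the CH2CO2Et arm at C3 can form.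

Step 2
Reactants: 3 ethyl 2-(7-hydroxy-8-methoxy-2-oxo-2H-chromen-3-yl)acetate
Product: 5 2-[7-(benzyloxy)-8-methoxy-2-oxo-2H-chromen-3-yl]acetic acid, via benzyl ether ester 4 (not isolated)
Conditions: BnBr, K2CO3, DMF, rt; then LiOH, THF–H2O, rt; HCl to pH 2
Reagents that add atoms: benzyl bromide BrCc1ccccc1; lithium hydroxide [Li+].[OH-]
Why: Williamson etherification of the acidic 7-OH followed by saponification, after which any ring-opened coumarinate relactonises on acidification because its Z-cinnamate geometry is kept.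

Step 3
Reactants: 6 hex-5-yn-2-one
Product: 7 2-methylhex-1-en-5-yne
Conditions: Ph3PCH3Br, KOtBu, Et2O, 0 °C to rt
Reagents that add atoms: methyltriphenylphosphonium bromide C[P+](c1ccccc1)(c1ccccc1)c1ccccc1.[Br-]
Why: Wittig methylenation of a methyl ketone, which the terminal alkyne tolerates.

Step 4
Reactants: 7 2-methylhex-1-en-5-yne
Product: 10 (2E)-3,6-dimethylhepta-2,6-dien-1-ol, via alkenylalane 8 (not isolated), via lithium aluminate 9 (not isolated)
Conditions: AlMe3, Cp2ZrCl2 (20 mol %), CH2Cl2, rt; evaporate; n-BuLi, hexane–THF, −78 to 0 °C; (CH2O)n, rt; aq. HCl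
Reagents that add atoms: trimethylaluminium C[Al](C)C; formaldehyde (from paraformaldehyde) C=O; n-butyllithium [Li]CCCC (kept only in intermediate 9)
Why: Negishi carboalumination adds CH3 and Al syn and regioselectively across the terminal alkyne while the 1,1-disubstituted alkene is inert, and hydroxymethylation of the aluminate with retention fixes the E-trisubstituted alkene.

Step 5
Reactants: 5 2-[7-(benzyloxy)-8-methoxy-2-oxo-2H-chromen-3-yl]acetic acid; 10 (2E)-3,6-dimethylhepta-2,6-dien-1-ol
Product: 11 (2E)-3,6-dimethylhepta-2,6-dien-1-yl 2-[7-(benzyloxy)-8-methoxy-2-oxo-2H-chromen-3-yl]acetate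
Conditions: EDC·HCl, DMAP (10 mol %), CH2Cl2, 0 °C to rt
Reagents that add atoms: none
Why: Steglich-type carbodiimide esterification of a primary allylic alcohol under near-neutral conditions that avoid allylic ionisation.

Step 6
Reactants: 11 (2E)-3,6-dimethylhepta-2,6-dien-1-yl 2-[7-(benzyloxy)-8-methoxy-2-oxo-2H-chromen-3-yl]acetate
Product: 13 (2R,3R)-2-[7-(benzyloxy)-8-methoxy-2-oxo-2H-chromen-3-yl]-3-ethenyl-3,6-dimethylhept-6-enoic acid, via boron ketene acetal 12 (not isolated)
Conditions: (1S,2S)-N,N'-bis{[3,5-bis(trifluoromethyl)phenyl]sulfonyl}-1,2-diphenylethane-1,2-diamine, BBr3, CH2Cl2, rt, then vacuum; 11, iPr2NEt, CH2Cl2, −78 °C to 4 °C; H2O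
Reagents that add atoms: (4S,5S)-2-bromo-4,5-diphenyl-1,3-bis{[3,5-bis(trifluoromethyl)phenyl]sulfonyl}-1,3,2-diazaborolidine BrB1N(S(=O)(=O)c2cc(C(F)(F)F)cc(C(F)(F)F)c2)[C@@H](c2ccccc2)[C@H](c2ccccc2)N1S(=O)(=O)c1cc(C(F)(F)F)cc(C(F)(F)F)c1 (boron unit kept only in intermediate 12)
Why: Enantioselective boron-enolate Ireland–Claisen rearrangement, in which soft enolisation of the acidic arylacetate CH2 gives the conjugated Z(O)-boron ketene acetal (coumarinyl cis to OB, avoiding allylic 1,3-strain), the chair transition state places the CH3 of the E-alkene axial and the chain equatorial so that C2 and the quaternary C3 are set together in the 2R*,3R* relation, and the C2-symmetric (S,S)-bis-sulfonamide on boron selects the enolate face and hence the absolute configuration.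

Step 7
Reactants: 13 (2R,3R)-2-[7-(benzyloxy)-8-methoxy-2-oxo-2H-chromen-3-yl]-3-ethenyl-3,6-dimethylhept-6-enoic acid
Product: 15 (2R,3R)-2-[7-(benzyloxy)-8-methoxy-2-oxo-2H-chromen-3-yl]-3-ethenyl-3,6-dimethylhept-6-enal, via acid chloride 14 (not isolated)
Conditions: 1-chloro-N,N,2-trimethylprop-1-en-1-amine, CH2Cl2, 0 °C; then LiAlH(OtBu)3, THF, −78 °C
Reagents that add atoms: 1-chloro-N,N,2-trimethylprop-1-en-1-amine CC(C)=C(Cl)N(C)C (chlorine kept only in intermediate 14)
Why: Neutral acid chloride formation and partial reduction with the bulky hydride LiAlH(OtBu)3, which at −78 °C attacks only the acid chloride, leaves lactone and alkenes alone and, without base, should not epimerise C2.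

Step 8
Reactants: 15 (2R,3R)-2-[7-(benzyloxy)-8-methoxy-2-oxo-2H-chromen-3-yl]-3-ethenyl-3,6-dimethylhept-6-enal
Product: 17 7-(benzyloxy)-3-[(1R,6R)-6-ethenyl-3,6-dimethylcyclohex-2-en-1-yl]-8-methoxy-2H-chromen-2-one, via triene 16 (not isolated)
Conditions: RhCl(PPh3)3 (3 mol %), PPh3, Me3SiCHN2, iPrOH, THF, rt; then toluene, second-generation Hoveyda–Grubbs catalyst RuCl2(=CH-C6H4-2-OiPr)(1,3-dimesitylimidazolidin-2-ylidene) (10 mol %), 70 °C
Reagents that add atoms: trimethylsilyldiazomethane C[Si](C)(C)C=[N+]=[N-] (its carbon is kept only in intermediate 16)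
Why: A rhodium-catalysed, salt-free Wittig methylenation turns the aldehyde of 15 into the vinyl group of triene 16 without base, so the epimerisable C–H next to it is untouched and the lactone carbonyl is ignored. The ruthenium carbene then exchanges onto this vinyl group and undergoes [2+2] cycloaddition and cycloreversion with the tethered isopropenyl group, expelling ethene and joining the former aldehyde carbon to the C(CH3) carbon; the closest known reaction type is ring-closing metathesis of a 1,7-diene to a trisubstituted cyclohexene run in sequence with a catalytic methylenation, overall a formal carbonyl–olefin metathesis. One ring is closed, the six-membered carbocycle, by union of a monosubstituted with a 1,1-disubstituted alkene, helped by the gem-dialkyl effect of the quaternary carbon in the tether. No stereocentre is created: the two existing ones are spectators and the new endocyclic alkene can only be Z within a six-membered ring. The step needs site selectivity: the carbene must load on the vinyl at the tertiary carbon and not on the vinyl at the quaternary carbon (which would lead to a cyclopentene), and this is secured by the neopentylic crowding of the latter, by the impossibility of a four-membered ring between the two vinyl groups and by the inertness of the electron-poor trisubstituted C3=C4 bond of the coumarin. At 70 °C the 1,5-diene unit of 16 should stay below the onset of a Cope shift.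

Step 9
Reactants: 18 7-hydroxy-8-methoxy-2H-chromen-2-one
Product: 19 7-(benzyloxy)-8-methoxy-2H-chromen-2-one
Conditions: BnBr, K2CO3, DMF, rt
Reagents that add atoms: benzyl bromide BrCc1ccccc1
Why: Williamson etherification of the acidic 7-OH.

Step 10
Reactants: 19 7-(benzyloxy)-8-methoxy-2H-chromen-2-one
Product: 20 7-(benzyloxy)-3-bromo-8-methoxy-2H-chromen-2-one
Conditions: NBS, MeCN, rt
Reagents that add atoms: N-bromosuccinimide O=C1CCC(=O)N1Br
Why: Electrophilic bromination at C3, the vinylogous para position of the 7-alkoxy group and the most nucleophilic carbon of a 7-alkoxycoumarin.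

Step 11
Reactants: 17 7-(benzyloxy)-3-[(1R,6R)-6-ethenyl-3,6-dimethylcyclohex-2-en-1-yl]-8-methoxy-2H-chromen-2-one; 20 7-(benzyloxy)-3-bromo-8-methoxy-2H-chromen-2-one
Product: 21 bis(benzyl ether) of the target, 7-(benzyloxy)-3-[(E)-2-{(1R,2R)-2-[7-(benzyloxy)-8-methoxy-2-oxo-2H-chromen-3-yl]-1,4-dimethylcyclohex-3-en-1-yl}ethenyl]-8-methoxy-2H-chromen-2-one
Conditions: Pd(OAc)2 (5 mol %), P(o-tol)3 (12 mol %), Et3N, DMF, 90 °C
Reagents that add atoms: none
Why: Mizoroki–Heck reaction, in which the C3–Br bond adds to zerovalent palladium, the only monosubstituted alkene inserts syn at its terminal carbon, and syn β-hydride elimination can involve only the CH2 that now bears the coumarin because the other neighbour is quaternary, giving the E-alkene without touching a stereocentre.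

Step 12
Reactants: 21 bis(benzyl ether) of the target
Product: 22 target, 7-hydroxy-3-[(E)-2-{(1R,2R)-2-(7-hydroxy-8-methoxy-2-oxo-2H-chromen-3-yl)-1,4-dimethylcyclohex-3-en-1-yl}ethenyl]-8-methoxy-2H-chromen-2-one
Conditions: BCl3, C6HMe5, CH2Cl2, −78 °C; then H2O
Reagents that add atoms: none
Why: Lewis-acid debenzylation of aryl benzyl ethers with pentamethylbenzene as a non-basic cation scavenger, which at −78 °C should spare the aryl methyl ethers, the lactones and all alkenes.

Compound list
1 | 2-methoxybenzene-1,3-diol | COc1c(O)cccc1O | starting material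
2 | diethyl 2-formylbutanedioate | CCOC(=O)CC(C=O)C(=O)OCC | starting material
3 | ethyl 2-(7-hydroxy-8-methoxy-2-oxo-2H-chromen-3-yl)acetate | CCOC(=O)Cc1cc2ccc(O)c(OC)c2oc1=O | intermediate
4 | ethyl 2-[7-(benzyloxy)-8-methoxy-2-oxo-2H-chromen-3-yl]acetate (not isolated) | CCOC(=O)Cc1cc2ccc(OCc3ccccc3)c(OC)c2oc1=O | intermediate
5 | 2-[7-(benzyloxy)-8-methoxy-2-oxo-2H-chromen-3-yl]acetic acid | OC(=O)Cc1cc2ccc(OCc3ccccc3)c(OC)c2oc1=O | intermediate
6 | hex-5-yn-2-one | CC(=O)CCC#C | starting material
7 | 2-methylhex-1-en-5-yne | C=C(C)CCC#C | intermediate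
8 | [(1E)-2,5-dimethylhexa-1,5-dien-1-yl]dimethylalane (not isolated) | C[Al](C)/C=C(\C)CCC(C)=C | intermediate
9 | lithium butyl[(1E)-2,5-dimethylhexa-1,5-dien-1-yl]dimethylaluminate (not isolated) | [Li+].CCCC[Al-](C)(C)/C=C(\C)CCC(C)=C | intermediate
10 | (2E)-3,6-dimethylhepta-2,6-dien-1-ol | OC/C=C(\C)CCC(C)=C | intermediate
11 | (2E)-3,6-dimethylhepta-2,6-dien-1-yl 2-[7-(benzyloxy)-8-methoxy-2-oxo-2H-chromen-3-yl]acetate | O=C(Cc1cc2ccc(OCc3ccccc3)c(OC)c2oc1=O)OC/C=C(\C)CCC(C)=C | intermediate
12 | Z(O)-boron ketene acetal of 11 carrying the (4S,5S)-diazaborolidine, coumarinyl cis to OB (not isolated) | COc1c(OCc2ccccc2)ccc2cc(/C=C(\OB3N(S(=O)(=O)c4cc(C(F)(F)F)cc(C(F)(F)F)c4)[C@@H](c4ccccc4)[C@H](c4ccccc4)N3S(=O)(=O)c3cc(C(F)(F)F)cc(C(F)(F)F)c3)OC/C=C(\C)CCC(C)=C)c(=O)oc12 | intermediate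
13 | (2R,3R)-2-[7-(benzyloxy)-8-methoxy-2-oxo-2H-chromen-3-yl]-3-ethenyl-3,6-dimethylhept-6-enoic acid | C=C[C@@](C)(CCC(C)=C)[C@@H](C(=O)O)c1cc2ccc(OCc3ccccc3)c(OC)c2oc1=O | intermediate
14 | (2R,3R)-acid chloride of 13 (not isolated) | C=C[C@@](C)(CCC(C)=C)[C@@H](C(=O)Cl)c1cc2ccc(OCc3ccccc3)c(OC)c2oc1=O | intermediate
15 | (2R,3R)-2-[7-(benzyloxy)-8-methoxy-2-oxo-2H-chromen-3-yl]-3-ethenyl-3,6-dimethylhept-6-enal | C=C[C@@](C)(CCC(C)=C)[C@@H](C=O)c1cc2ccc(OCc3ccccc3)c(OC)c2oc1=O | intermediate
16 | 7-(benzyloxy)-3-[(3R,4R)-4-ethenyl-4,7-dimethylocta-1,7-dien-3-yl]-8-methoxy-2H-chromen-2-one (not isolated) | C=C[C@@](C)(CCC(C)=C)[C@@H](C=C)c1cc2ccc(OCc3ccccc3)c(OC)c2oc1=O | intermediate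
17 | 7-(benzyloxy)-3-[(1R,6R)-6-ethenyl-3,6-dimethylcyclohex-2-en-1-yl]-8-methoxy-2H-chromen-2-one | C=C[C@@]1(C)CCC(C)=C[C@H]1c1cc2ccc(OCc3ccccc3)c(OC)c2oc1=O | intermediate
18 | 7-hydroxy-8-methoxy-2H-chromen-2-one | COc1c(O)ccc2ccc(=O)oc12 | starting material
19 | 7-(benzyloxy)-8-methoxy-2H-chromen-2-one | COc1c(OCc2ccccc2)ccc2ccc(=O)oc12 | intermediate
20 | 7-(benzyloxy)-3-bromo-8-methoxy-2H-chromen-2-one | COc1c(OCc2ccccc2)ccc2cc(Br)c(=O)oc12 | intermediate
21 | bis(benzyl ether) of the target, (R,R), E-alkene | COc1c(OCc2ccccc2)ccc2cc(/C=C/[C@@]3(C)CCC(C)=C[C@H]3c3cc4ccc(OCc5ccccc5)c(OC)c4oc3=O)c(=O)oc12 | intermediate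
22 | target CNP0264408.1 | COc1c(O)ccc2cc(/C=C/[C@@]3(C)CCC(C)=C[C@H]3c3cc4ccc(O)c(OC)c4oc3=O)c(=O)oc12 | target

Total step count: 12. Longest linear sequence: 8 steps (1, 2, 5, 6, 7, 8, 11, 12).

Steps most likely to fail

1. Step 8 (key step).
- What may go wrong: the ruthenium carbene may load on the quaternary vinyl group and close a five-membered ring. The catalyst may be slowed by residual phosphine or by chelation to the lactone carbonyl. The triene may undergo a slow [3,3] shift on long heating.
- Fallback (sets out from 13, comes back at 21): the order of events is changed so that the quaternary vinyl group no longer exists when the metathesis is run. Heck coupling of 13 with 20 (Pd(OAc)2, P(o-tol)3, Et3N, DMF, 80 °C; the monosubstituted alkene reacts before the isopropenyl group) gives the styryl acid F1. This is taken with the chloroenamine of step 7 to the acid chloride F2, and with LiAlH(OtBu)3 at −78 °C to the aldehyde F3. Ph3P=CH2 (from Ph3PCH3Br and KHMDS, THF, −78 °C) gives the tetraene F4, which is isolated and freed from phosphorus residues. Ring-closing metathesis with the second-generation Grubbs catalyst RuCl2(PCy3)(1,3-dimesitylimidazolidin-2-ylidene)(=CHPh) in CH2Cl2 at 40 °C gives 21.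

2. Step 6.
- What may go wrong: soft enolisation may be incomplete or unselective because the lactone carbonyl competes for boron. The enolate geometry may erode, the facial selectivity may be poor, and the rearrangement onto the fully substituted alkene terminus may be very slow.
- Fallback (sets out from 11, comes back at 13): a classical Ireland–Claisen rearrangement followed by resolution. LiHMDS in THF–DMPU at −78 °C and Me3SiCl give the (Z)-trimethylsilyl ketene acetal F5. This rearranges at 40 °C through the same chair and, after mild acidic work-up, gives the racemic (2R*,3R*)-acid F6. Fractional crystallisation with 1-phenylethylamine of the required handedness separates the 1-phenylethylammonium salt F7 of the (2R,3R)-acid, and acidification returns 13.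

3. Step 7.
- What may go wrong: the aldehyde may be over-reduced, hydride delivery to the hindered acyl chloride may be sluggish, and C2 may lose configuration through ketene or enol formation.
- Fallback (sets out from 13, comes back at 15): a detour through the alcohol oxidation level. Isobutyl chloroformate and N-methylmorpholine (THF, −15 °C) give the mixed anhydride F8, NaBH4 in THF–MeOH reduces it to the primary alcohol F9, and Dess–Martin periodinane (CH2Cl2, NaHCO3) oxidises F9 to 15.

Further compounds
F1 | step 8 | (2R,3R)-2-[7-(benzyloxy)-8-methoxy-2-oxo-2H-chromen-3-yl]-3-{(E)-2-[7-(benzyloxy)-8-methoxy-2-oxo-2H-chromen-3-yl]ethenyl}-3,6-dimethylhept-6-enoic acid | COc1c(OCc2ccccc2)ccc2cc(/C=C/[C@@](C)(CCC(C)=C)[C@@H](C(=O)O)c3cc4ccc(OCc5ccccc5)c(OC)c4oc3=O)c(=O)oc12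
F2 | step 8 | acid chloride of F1 | COc1c(OCc2ccccc2)ccc2cc(/C=C/[C@@](C)(CCC(C)=C)[C@@H](C(=O)Cl)c3cc4ccc(OCc5ccccc5)c(OC)c4oc3=O)c(=O)oc12
F3 | step 8 | (2R,3R)-aldehyde corresponding to F1 | COc1c(OCc2ccccc2)ccc2cc(/C=C/[C@@](C)(CCC(C)=C)[C@@H](C=O)c3cc4ccc(OCc5ccccc5)c(OC)c4oc3=O)c(=O)oc12
F4 | step 8 | open-chain tetraene, the 1,7-diene carrying both benzylated coumarins | COc1c(OCc2ccccc2)ccc2cc(/C=C/[C@@](C)(CCC(C)=C)[C@@H](C=C)c3cc4ccc(OCc5ccccc5)c(OC)c4oc3=O)c(=O)oc12
F5 | step 6 | (Z)-trimethylsilyl ketene acetal of 11 | COc1c(OCc2ccccc2)ccc2cc(/C=C(\O[Si](C)(C)C)OC/C=C(\C)CCC(C)=C)c(=O)oc12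
F6 | step 6 | racemic (2R*,3R*)-acid, both enantiomers | C=C[C@@](C)(CCC(C)=C)[C@@H](C(=O)O)c1cc2ccc(OCc3ccccc3)c(OC)c2oc1=O.C=C[C@](C)(CCC(C)=C)[C@H](C(=O)O)c1cc2ccc(OCc3ccccc3)c(OC)c2oc1=O
F7 | step 6 | 1-phenylethylammonium salt of 13 (the structure does not show the hand of the amine) | C=C[C@@](C)(CCC(C)=C)[C@@H](C(=O)[O-])c1cc2ccc(OCc3ccccc3)c(OC)c2oc1=O.CC([NH3+])c1ccccc1
F8 | step 7 | mixed isobutyl carbonic anhydride of 13 | C=C[C@@](C)(CCC(C)=C)[C@@H](C(=O)OC(=O)OCC(C)C)c1cc2ccc(OCc3ccccc3)c(OC)c2oc1=O
F9 | step 7 | 7-(benzyloxy)-3-[(2R,3R)-3-ethenyl-1-hydroxy-3,6-dimethylhept-6-en-2-yl]-8-methoxy-2H-chromen-2-one | C=C[C@@](C)(CCC(C)=C)[C@@H](CO)c1cc2ccc(OCc3ccccc3)c(OC)c2oc1=O
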